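Retrosynthesis: the C2'–O ester bond is cut first, then the pyranone (C4–C4a and the C8a–O–C2 ester), then the benzene ring itself across C4a–C5, C4a–C8a, C6–C7 and C7–C8, and last the enone C=C and the two C3'–CH3 bonds.
Forward order: the side chain is built on the sugar lactone, ring A (benzene, C4a–C8a) is grown onto it by photo-Wolff benzannulation, ring B (pyranone) is closed by hydroarylation, and the ester is attached last.
Enabling feature: on ring A the oxygens at C7 and C8a are 1,3 to each other, the side chain at C6 is ortho to O–C7, and C5, C8 and C4a carry hydrogen. This is the pattern a vinylketene and a siloxyalkyne produce.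
Stereochemistry: C1' and C2' (both R, erythro) are C3 and C2 of 2,3-O-isopropylidene-D-erythronolactone and stay locked cis in the dioxolane until ring B is complete; the acyl stereocentre comes from (R)-2-methylbutanoic acid.
Key step: step 8

Remark: (triisopropylsiloxy)acetylene is assumed not to be purchasable and is made in steps 6 and 7; ring atoms carry coumarin locants and the side chain runs from C1' (benzylic) to C3' (dimethyl carbinol).
Abbreviation: Dx = (4R,5R)-2,2-dimethyl-5-[2-(triethylsilyloxy)propan-2-yl]-1,3-dioxolan-4-yl.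

Step 1
Reactants: 1 2,3-O-isopropylidene-D-erythronolactone
Product: 2 2-[(4R,5R)-5-(hydroxymethyl)-2,2-dimethyl-1,3-dioxolan-4-yl]propan-2-ol
Conditions: MeMgBr (3 equiv), THF, 0 °C to rt; aq. NH4Cl
Reagents that add atoms: methylmagnesium bromide, C[Mg]Br
Why: Double Grignard addition to the lactone carbonyl (through the methyl ketone released on ring opening) gives the tertiary carbinol C3' and frees the primary alcohol, while both acetonide stereocentres are untouched.

Step 2
Reactants: 2 2-[(4R,5R)-5-(hydroxymethyl)-2,2-dimethyl-1,3-dioxolan-4-yl]propan-2-ol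
Product: 3 triethyl(Dx-methoxy)silane (bis-triethylsilyl ether)
Conditions: Et3SiOTf (2.5 equiv), 2,6-lutidine, CH2Cl2, −78 to 0 °C
Reagents that add atoms: triethylsilyl trifluoromethanesulfonate, CC[Si](CC)(CC)OS(=O)(=O)C(F)(F)F
Why: A silyl triflate with a hindered pyridine base silylates both hydroxyls, including the tertiary one that a silyl chloride would leave free (exhaustive O-silylation).

Step 3
Reactants: 3 triethyl(Dx-methoxy)silane
Product: 4 (4S,5R)-2,2-dimethyl-5-[2-(triethylsilyloxy)propan-2-yl]-1,3-dioxolane-4-carbaldehyde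
Conditions: (COCl)2, DMSO, CH2Cl2, −78 to −40 °C; i-Pr2NEt, −78 to 0 °C; crude product used at once
Reagents that add atoms: none
Why: Under Swern conditions chlorodimethylsulfonium chloride cleaves a primary triethylsilyl ether and oxidises it in the same flask while the tertiary silyl ether and the acetonide remain (Swern oxidation of a primary silyl ether); cold addition of the hindered amine and immediate use guard the α-stereocentre (later C1') against epimerisation.

Step 4
Reactants: 4 (4S,5R)-2,2-dimethyl-5-[2-(triethylsilyloxy)propan-2-yl]-1,3-dioxolane-4-carbaldehyde; 5 1-(triphenyl-λ5-phosphanylidene)propan-2-one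
Product: 6 (E)-4-Dx-but-3-en-2-one
Conditions: CH2Cl2, rt to 40 °C
Reagents that add atoms: none
Why: Wittig olefination with a ketone-stabilised ylide under neutral conditions should give the (E)-enone without disturbing the adjacent alkoxy stereocentre.

Step 5
Reactants: 6 (E)-4-Dx-but-3-en-2-one
Product: 8 (E)-1-diazo-4-Dx-but-3-en-2-one, via trifluoroacetyl diketone 7 (not isolated)
Conditions: LiN(SiMe3)2, THF, −78 °C; CF3CO2CH2CF3; dil. HCl wash; then 4-AcNHC6H4SO2N3, Et3N, H2O (1 equiv), MeCN, rt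
Reagents that add atoms: 4-acetamidobenzenesulfonyl azide, CC(=O)Nc1ccc(cc1)S(=O)(=O)N=[N+]=[N-]
Why: Kinetic deprotonation at the methyl group, Claisen trifluoroacetylation and deacylative diazo transfer (Regitz-type, the trifluoroacetyl group leaving with the sulfonamide) is the standard entry to α'-diazo enones, which direct diazo transfer does not reach.

Step 6
Reactants: 9 2-bromo-1,1-diethoxyethane
Product: 11 (Z)-(2-bromoethenyloxy)tri(propan-2-yl)silane, via bromoacetaldehyde 10 (not isolated)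
Conditions: 2 M HCl aq., 60 °C; CH2Cl2 extraction, MgSO4; then i-Pr3SiOTf, i-Pr2NEt, CH2Cl2, −78 to 0 °C
Reagents that add atoms: water, O; triisopropylsilyl trifluoromethanesulfonate, CC(C)[Si](OS(=O)(=O)C(F)(F)F)(C(C)C)C(C)C
Why: Acetal hydrolysis releases the aldehyde, and soft enolisation with a silyl triflate and a hindered amine gives the silyl enol ether (mainly Z; either isomer serves in step 7), the bulky amine avoiding N-alkylation by the α-bromo aldehyde.

Step 7
Reactants: 11 (Z)-(2-bromoethenyloxy)tri(propan-2-yl)silane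
Product: 13 (ethynyloxy)tri(propan-2-yl)silane [(triisopropylsiloxy)acetylene], via lithium siloxyacetylide 12 (not isolated)
Conditions: LiN(i-Pr)2 (2.2 equiv), THF, −78 °C; aq. NH4Cl, −78 °C to rt
Reagents that add atoms: none
Why: Amide base removes HBr from the 2-bromovinyl ether (anti-elimination, or α-lithiation and Fritsch–Buttenberg–Wiechell 1,2-hydrogen shift, both leading to the same alkyne), the dehydrohalogenation by which alkoxyacetylenes are classically made; the second equivalent holds the product as its acetylide until the cold quench, and the bulky silyl group resists attack at silicon.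

Step 8
Reactants: 8 (E)-1-diazo-4-Dx-but-3-en-2-one; 13 (triisopropylsiloxy)acetylene
Product: 18 2-Dx-5-[tri(propan-2-yl)silyloxy]phenol, via vinylketene 14 (not isolated), via alkenylcyclobutenone 15 (not isolated), via dienylketene 16 (not isolated), via cyclohexadienone 17 (not isolated)
Conditions: 13 (2 equiv), hν (254 nm, Vycor), degassed ClCH2CH2Cl, rt; then 80 °C
Reagents that add atoms: none
Why: Light expels N2 from the diazo ketone with 1,2-shift of the alkenyl group (Wolff rearrangement, making C4a–C5) to give vinylketene 14, whose carbonyl carbon is attacked by the nucleophilic CH terminus of the siloxyalkyne in a (2+2) cycloaddition (making C7–C8 and C4a–C8a) that gives the 4-alkenyl-3-siloxycyclobutenone 15. Warming opens 15 by reversible four-electron electrocyclic cleavage to dienylketene 16, and ring A, the only ring that remains, closes by six-electron disrotatory electrocyclisation between the ketene carbon and the alkene terminus (C6–C7), after which cyclohexadienone 17 tautomerises to the phenol. The closest known reaction is the Danheiser benzannulation in its diazo ketone form with siloxyalkynes, which gives resorcinol monosilyl ethers. No stereocentre is created: the sp3 carbons of 15 and 17 are transient, and C1' and C2' lie outside the reacting π-system and stay cis in the dioxolane. Only regiochemistry must be controlled, and the polarisation of the siloxyalkyne fixes it, putting the silyloxy carbon at C8a, the free hydroxyl (the former ketene oxygen) at C7 and the side chain at C6 ortho to it. Excess alkyne and a dilute, degassed solution should limit ketene dimerisation and acylation of the product phenol by 14.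

Step 9
Reactants: 18 2-Dx-5-[tri(propan-2-yl)silyloxy]phenol
Product: 19 (3-methoxy-4-Dx-phenoxy)tri(propan-2-yl)silane
Conditions: MeI, K2CO3, acetone, rt
Reagents that add atoms: iodomethane, CI
Why: Williamson O-methylation of the only free hydroxyl, the C7 phenol, under mild carbonate conditions that should leave the aryl silyl ether in place.

Step 10
Reactants: 19 (3-methoxy-4-Dx-phenoxy)tri(propan-2-yl)silane
Product: 20 3-methoxy-4-Dx-phenol
Conditions: Bu4NF (1.1 equiv), AcOH (1.1 equiv), THF, 0 °C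
Reagents that add atoms: none
Why: Buffered fluoride cleaves an aryl silyl ether (phenoxide leaving group) much faster than the hindered tertiary alkyl triethylsilyl ether, so only the C8a oxygen is freed.

Step 11
Reactants: 20 3-methoxy-4-Dx-phenol; 21 propiolic acid
Product: 22 3-methoxy-4-Dx-phenyl prop-2-ynoate
Conditions: DCC, DMAP (5 mol%), CH2Cl2, −20 to 0 °C
Reagents that add atoms: none
Why: Steglich esterification of the phenol at low temperature gives the aryl propiolate, the tertiary silyl ether and the acetonide being inert.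

Step 12
Reactants: 22 3-methoxy-4-Dx-phenyl prop-2-ynoate
Product: 23 7-methoxy-6-Dx-2H-chromen-2-one
Conditions: Ph3PAuCl (5 mol%), AgSbF6 (5 mol%), CH2Cl2, rt
Reagents that add atoms: none
Why: Cationic monovalent gold activates the alkyne for 6-endo intramolecular hydroarylation (Friedel–Crafts-type alkenylation) at C4a, para to the methoxy group, because the carbon between the two oxygens (C8) is shielded by the methoxy methyl that the C6 substituent pushes toward it; protodeauration then gives the pyranone.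

Step 13
Reactants: 23 7-methoxy-6-Dx-2H-chromen-2-one
Product: 24 7-methoxy-6-[(1R,2R)-1,2,3-trihydroxy-3-methylbutyl]-2H-chromen-2-one
Conditions: 2 M HCl aq./THF, 40 °C
Reagents that add atoms: none
Why: Aqueous acid hydrolyses the acetonide and the tertiary silyl ether in one operation; the coumarin tolerates it, and the moderate temperature is chosen to avoid ionisation at the benzylic C1'.

Step 14
Reactants: 24 7-methoxy-6-[(1R,2R)-1,2,3-trihydroxy-3-methylbutyl]-2H-chromen-2-one
Product: 25 6-[(1R,2R)-2,3-dihydroxy-3-methyl-1-(triethylsilyloxy)butyl]-7-methoxy-2H-chromen-2-one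
Conditions: Et3SiCl (1.1 equiv), imidazole, CH2Cl2/DMF, −40 to 0 °C
Reagents that add atoms: chlorotriethylsilane, CC[Si](Cl)(CC)CC
Why: The benzylic C1' hydroxyl is the least hindered of the three (C2'–OH is flanked by the quaternary carbinol carbon, C3'–OH is tertiary), so one equivalent of silyl chloride at low temperature should silylate it selectively.

Step 15
Reactants: 25 6-[(1R,2R)-2,3-dihydroxy-3-methyl-1-(triethylsilyloxy)butyl]-7-methoxy-2H-chromen-2-one; 26 (R)-2-methylbutanoic acid
Product: 27 (1R,2R)-3-hydroxy-1-(7-methoxy-2-oxo-2H-chromen-6-yl)-3-methyl-1-(triethylsilyloxy)butan-2-yl (2R)-2-methylbutanoate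
Conditions: DCC, DMAP, CH2Cl2, rt
Reagents that add atoms: none
Why: Steglich esterification acylates the only remaining secondary hydroxyl (C2'–OH), the tertiary C3'–OH being unreactive, and a simple α-branched alkanoic acid is not prone to racemisation under these conditions.

Step 16
Reactants: 27 (1R,2R)-3-hydroxy-1-(7-methoxy-2-oxo-2H-chromen-6-yl)-3-methyl-1-(triethylsilyloxy)butan-2-yl (2R)-2-methylbutanoate
Product: 28 (1R,2R)-1,3-dihydroxy-1-(7-methoxy-2-oxo-2H-chromen-6-yl)-3-methylbutan-2-yl (2R)-2-methylbutanoate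
Conditions: HF·pyridine, pyridine, THF, 0 °C
Reagents that add atoms: none
Why: Buffered HF·pyridine removes the benzylic silyl ether under non-basic conditions, which should avoid 1,2-acyl migration from O2' to O1' or O3'.

Compound list
1 | 2,3-O-isopropylidene-D-erythronolactone, (3aR,6aR)-2,2-dimethyldihydrofuro[3,4-d][1,3]dioxol-4(3aH)-one | CC1(C)O[C@@H]2[C@H](O1)COC2=O | starting material
2 | 2-[(4R,5R)-5-(hydroxymethyl)-2,2-dimethyl-1,3-dioxolan-4-yl]propan-2-ol | OC[C@H]1OC(C)(C)O[C@H]1C(C)(C)O | intermediate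
3 | triethyl({(4R,5R)-2,2-dimethyl-5-[2-(triethylsilyloxy)propan-2-yl]-1,3-dioxolan-4-yl}methoxy)silane | CC[Si](CC)(CC)OC[C@H]1OC(C)(C)O[C@H]1C(C)(C)O[Si](CC)(CC)CC | intermediate
4 | (4S,5R)-2,2-dimethyl-5-[2-(triethylsilyloxy)propan-2-yl]-1,3-dioxolane-4-carbaldehyde | O=C[C@H]1OC(C)(C)O[C@H]1C(C)(C)O[Si](CC)(CC)CC | intermediate
5 | 1-(triphenyl-λ5-phosphanylidene)propan-2-one | CC(=O)C=P(c1ccccc1)(c1ccccc1)c1ccccc1 | starting material
6 | (E)-4-{(4R,5R)-2,2-dimethyl-5-[2-(triethylsilyloxy)propan-2-yl]-1,3-dioxolan-4-yl}but-3-en-2-one | CC(=O)/C=C/[C@H]1OC(C)(C)O[C@H]1C(C)(C)O[Si](CC)(CC)CC | intermediate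
7 | (E)-6-{(4R,5R)-2,2-dimethyl-5-[2-(triethylsilyloxy)propan-2-yl]-1,3-dioxolan-4-yl}-1,1,1-trifluorohex-5-ene-2,4-dione | O=C(CC(=O)C(F)(F)F)/C=C/[C@H]1OC(C)(C)O[C@H]1C(C)(C)O[Si](CC)(CC)CC | intermediate
8 | (E)-1-diazo-4-{(4R,5R)-2,2-dimethyl-5-[2-(triethylsilyloxy)propan-2-yl]-1,3-dioxolan-4-yl}but-3-en-2-one | [N-]=[N+]=CC(=O)/C=C/[C@H]1OC(C)(C)O[C@H]1C(C)(C)O[Si](CC)(CC)CC | intermediate
9 | 2-bromo-1,1-diethoxyethane (bromoacetaldehyde diethyl acetal) | CCOC(CBr)OCC | starting material
10 | bromoacetaldehyde | O=CCBr | intermediate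
11 | (Z)-(2-bromoethenyloxy)tri(propan-2-yl)silane | Br/C=C\O[Si](C(C)C)(C(C)C)C(C)C | intermediate
12 | lithium 2-[tri(propan-2-yl)silyloxy]ethynide | [Li]C#CO[Si](C(C)C)(C(C)C)C(C)C | intermediate
13 | (ethynyloxy)tri(propan-2-yl)silane, (triisopropylsiloxy)acetylene | C#CO[Si](C(C)C)(C(C)C)C(C)C | intermediate
14 | (3E)-4-{(4R,5R)-2,2-dimethyl-5-[2-(triethylsilyloxy)propan-2-yl]-1,3-dioxolan-4-yl}buta-1,3-dien-1-one | O=C=C/C=C/[C@H]1OC(C)(C)O[C@H]1C(C)(C)O[Si](CC)(CC)CC | intermediate
15 | 4-[(E)-2-{(4R,5R)-2,2-dimethyl-5-[2-(triethylsilyloxy)propan-2-yl]-1,3-dioxolan-4-yl}ethenyl]-3-[tri(propan-2-yl)silyloxy]cyclobut-2-en-1-one (both C4 epimers) | O=C1C=C(O[Si](C(C)C)(C(C)C)C(C)C)C1/C=C/[C@H]2OC(C)(C)O[C@H]2C(C)(C)O[Si](CC)(CC)CC | intermediate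
16 | (3E,5E)-6-{(4R,5R)-2,2-dimethyl-5-[2-(triethylsilyloxy)propan-2-yl]-1,3-dioxolan-4-yl}-3-[tri(propan-2-yl)silyloxy]hexa-1,3,5-trien-1-one (C2 and C5 cis across C3=C4) | O=C=C/C(O[Si](C(C)C)(C(C)C)C(C)C)=C\C=C\[C@H]1OC(C)(C)O[C@H]1C(C)(C)O[Si](CC)(CC)CC | intermediate
17 | 6-{(4R,5R)-2,2-dimethyl-5-[2-(triethylsilyloxy)propan-2-yl]-1,3-dioxolan-4-yl}-3-[tri(propan-2-yl)silyloxy]cyclohexa-2,4-dien-1-one (both C6 epimers) | O=C1C=C(O[Si](C(C)C)(C(C)C)C(C)C)C=CC1[C@H]2OC(C)(C)O[C@H]2C(C)(C)O[Si](CC)(CC)CC | intermediate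
18 | 2-{(4R,5R)-2,2-dimethyl-5-[2-(triethylsilyloxy)propan-2-yl]-1,3-dioxolan-4-yl}-5-[tri(propan-2-yl)silyloxy]phenol | Oc1cc(O[Si](C(C)C)(C(C)C)C(C)C)ccc1[C@H]2OC(C)(C)O[C@H]2C(C)(C)O[Si](CC)(CC)CC | intermediate
19 | (3-methoxy-4-{(4R,5R)-2,2-dimethyl-5-[2-(triethylsilyloxy)propan-2-yl]-1,3-dioxolan-4-yl}phenoxy)tri(propan-2-yl)silane | COc1cc(O[Si](C(C)C)(C(C)C)C(C)C)ccc1[C@H]2OC(C)(C)O[C@H]2C(C)(C)O[Si](CC)(CC)CC | intermediate
20 | 3-methoxy-4-{(4R,5R)-2,2-dimethyl-5-[2-(triethylsilyloxy)propan-2-yl]-1,3-dioxolan-4-yl}phenol | COc1cc(O)ccc1[C@H]2OC(C)(C)O[C@H]2C(C)(C)O[Si](CC)(CC)CC | intermediate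
21 | propiolic acid (prop-2-ynoic acid) | C#CC(=O)O | starting material
22 | 3-methoxy-4-{(4R,5R)-2,2-dimethyl-5-[2-(triethylsilyloxy)propan-2-yl]-1,3-dioxolan-4-yl}phenyl prop-2-ynoate | COc1cc(OC(=O)C#C)ccc1[C@H]2OC(C)(C)O[C@H]2C(C)(C)O[Si](CC)(CC)CC | intermediate
23 | 7-methoxy-6-{(4R,5R)-2,2-dimethyl-5-[2-(triethylsilyloxy)propan-2-yl]-1,3-dioxolan-4-yl}-2H-chromen-2-one | COc1cc2oc(=O)ccc2cc1[C@H]3OC(C)(C)O[C@H]3C(C)(C)O[Si](CC)(CC)CC | intermediate
24 | 7-methoxy-6-[(1R,2R)-1,2,3-trihydroxy-3-methylbutyl]-2H-chromen-2-one | COc1cc2oc(=O)ccc2cc1[C@@H](O)[C@@H](O)C(C)(C)O | intermediate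
25 | 6-[(1R,2R)-2,3-dihydroxy-3-methyl-1-(triethylsilyloxy)butyl]-7-methoxy-2H-chromen-2-one | COc1cc2oc(=O)ccc2cc1[C@@H](O[Si](CC)(CC)CC)[C@@H](O)C(C)(C)O | intermediate
26 | (R)-2-methylbutanoic acid | CC[C@@H](C)C(=O)O | starting material
27 | (1R,2R)-3-hydroxy-1-(7-methoxy-2-oxo-2H-chromen-6-yl)-3-methyl-1-(triethylsilyloxy)butan-2-yl (2R)-2-methylbutanoate | COc1cc2oc(=O)ccc2cc1[C@@H](O[Si](CC)(CC)CC)[C@@H](OC(=O)[C@H](C)CC)C(C)(C)O | intermediate
28 | (1R,2R)-1,3-dihydroxy-1-(7-methoxy-2-oxo-2H-chromen-6-yl)-3-methylbutan-2-yl (2R)-2-methylbutanoate | CC[C@@H](C)C(=O)O[C@H]([C@H](O)c1cc2ccc(=O)oc2cc1OC)C(C)(C)O | target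

Total step count: 16. Longest linear sequence: 14 steps (steps 1–5 and 8–16, from lactone 1); steps 6 and 7 form the short branch to alkyne 13.

Steps most likely to fail

Step 8 (benzannulation). Under irradiation the enone may isomerise about its C=C bond, and the excited diazo ketone may be diverted (carbene capture by a dioxolane oxygen, secondary photolysis). The unsubstituted siloxyalkyne may also trap the ketene too slowly to outrun ketene dimerisation. The fallback sets out from aldehyde 4 and returns at phenol 18; it generates the vinylketene in the dark by dehydrochlorination. Wittig reaction of 4 with the ylide from (2-carboxyethyl)triphenylphosphonium bromide and NaN(SiMe3)2 (THF, −78 °C to rt) should give (Z)-4-Dx-but-3-enoic acid F1. 1-Chloro-N,N,2-trimethylprop-1-en-1-amine (CH2Cl2, 0 °C) should convert it under neutral conditions into (Z)-4-Dx-but-3-enoyl chloride F2. Slow addition of F2 to Et3N and 13 in toluene (rt, then 80 °C) should eliminate HCl to give (3Z)-4-Dx-buta-1,3-dien-1-one F3. This ketene is expected to follow the same course through 4-[(Z)-2-Dx-ethenyl]-3-[tri(propan-2-yl)silyloxy]cyclobut-2-en-1-one F4 and (3E,5Z)-6-Dx-3-[tri(propan-2-yl)silyloxy]hexa-1,3,5-trien-1-one F5 to cyclohexadienone 17 and phenol 18.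

Step 14 (monosilylation). Discrimination between O1' and O2' may be incomplete, or the silyl group may move between them during the acylation, and either would end in the regioisomeric ester. The fallback sets out from triol 24 and returns at target 28; it relies on ring size instead of rate. Equilibrating acetalisation of 24 with 4-methoxybenzaldehyde dimethyl acetal (camphorsulfonic acid cat., CH2Cl2, rt) should favour the six-membered acetal across O1' and O3', 6-[(4R,5R)-5-hydroxy-2-(4-methoxyphenyl)-6,6-dimethyl-1,3-dioxan-4-yl]-7-methoxy-2H-chromen-2-one F6. In F6 both aryl groups and the C2' hydroxyl can be equatorial, whereas a dioxolane across O1'/O2' would carry cis substituents. Steglich esterification with 26 (DCC, DMAP, CH2Cl2) should then give (4R,5R)-4-(7-methoxy-2-oxo-2H-chromen-6-yl)-2-(4-methoxyphenyl)-6,6-dimethyl-1,3-dioxan-5-yl (2R)-2-methylbutanoate F7, and aqueous acetic acid (rt) removes the acetal to give 28 without any basic step.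

Step 12 (hydroarylation). Ring closure may occur at C8, between the two oxygens, in competition with C4a, and the Lewis acidic metal salts may strip the acetal or silyl group. The fallback sets out from phenol 20 and returns at coumarin 23; it places the carbon substituent at C4a first. Magnesium-directed ortho-formylation (MgCl2, Et3N, paraformaldehyde, MeCN, 80 °C), which prefers the less hindered ortho position para to the methoxy group, should give 2-hydroxy-4-methoxy-5-Dx-benzaldehyde F8. Heating with Ph3P=C=C=O (toluene, 110 °C) should acylate the phenol to the ylide ester 2-formyl-5-methoxy-4-Dx-phenyl (triphenyl-λ5-phosphanylidene)acetate F9, which is not isolated and closes the pyranone to 23 by intramolecular Wittig reaction.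

Further compounds
F1 | step 8 | (Z)-4-{(4R,5R)-2,2-dimethyl-5-[2-(triethylsilyloxy)propan-2-yl]-1,3-dioxolan-4-yl}but-3-enoic acid | OC(=O)C/C=C\[C@H]1OC(C)(C)O[C@H]1C(C)(C)O[Si](CC)(CC)CC
F2 | step 8 | (Z)-4-{(4R,5R)-2,2-dimethyl-5-[2-(triethylsilyloxy)propan-2-yl]-1,3-dioxolan-4-yl}but-3-enoyl chloride | ClC(=O)C/C=C\[C@H]1OC(C)(C)O[C@H]1C(C)(C)O[Si](CC)(CC)CC
F3 | step 8 | (3Z)-4-{(4R,5R)-2,2-dimethyl-5-[2-(triethylsilyloxy)propan-2-yl]-1,3-dioxolan-4-yl}buta-1,3-dien-1-one | O=C=C/C=C\[C@H]1OC(C)(C)O[C@H]1C(C)(C)O[Si](CC)(CC)CC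
F4 | step 8 | 4-[(Z)-2-{(4R,5R)-2,2-dimethyl-5-[2-(triethylsilyloxy)propan-2-yl]-1,3-dioxolan-4-yl}ethenyl]-3-[tri(propan-2-yl)silyloxy]cyclobut-2-en-1-one (both C4 epimers) | O=C1C=C(O[Si](C(C)C)(C(C)C)C(C)C)C1/C=C\[C@H]2OC(C)(C)O[C@H]2C(C)(C)O[Si](CC)(CC)CC
F5 | step 8 | (3E,5Z)-6-{(4R,5R)-2,2-dimethyl-5-[2-(triethylsilyloxy)propan-2-yl]-1,3-dioxolan-4-yl}-3-[tri(propan-2-yl)silyloxy]hexa-1,3,5-trien-1-one | O=C=C/C(O[Si](C(C)C)(C(C)C)C(C)C)=C\C=C/[C@H]1OC(C)(C)O[C@H]1C(C)(C)O[Si](CC)(CC)CC
F6 | step 14 | 6-[(4R,5R)-5-hydroxy-2-(4-methoxyphenyl)-6,6-dimethyl-1,3-dioxan-4-yl]-7-methoxy-2H-chromen-2-one (acetal carbon unassigned, aryl expected equatorial) | COc1cc2oc(=O)ccc2cc1[C@H]3OC(c4ccc(OC)cc4)OC(C)(C)[C@@H]3O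
F7 | step 14 | (4R,5R)-4-(7-methoxy-2-oxo-2H-chromen-6-yl)-2-(4-methoxyphenyl)-6,6-dimethyl-1,3-dioxan-5-yl (2R)-2-methylbutanoate (acetal carbon unassigned) | COc1cc2oc(=O)ccc2cc1[C@H]3OC(c4ccc(OC)cc4)OC(C)(C)[C@@H]3OC(=O)[C@H](C)CC
F8 | step 12 | 2-hydroxy-4-methoxy-5-{(4R,5R)-2,2-dimethyl-5-[2-(triethylsilyloxy)propan-2-yl]-1,3-dioxolan-4-yl}benzaldehyde | COc1cc(O)c(C=O)cc1[C@H]2OC(C)(C)O[C@H]2C(C)(C)O[Si](CC)(CC)CC
F9 | step 12 | 2-formyl-5-methoxy-4-{(4R,5R)-2,2-dimethyl-5-[2-(triethylsilyloxy)propan-2-yl]-1,3-dioxolan-4-yl}phenyl (triphenyl-λ5-phosphanylidene)acetate | COc1cc(OC(=O)C=P(c2ccccc2)(c2ccccc2)c2ccccc2)c(C=O)cc1[C@H]3OC(C)(C)O[C@H]3C(C)(C)O[Si](CC)(CC)CC
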